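**Retrosynthetic overview**

- Feature: the ester carbonyl carbon lies between C1 of ring B (the benzoate ring, flanked by C2–OMe and C6–propyl) and the oxygen on C3 of ring A (the acetophenone ring, the middle of the three adjacent oxygens on C2, C3 and C4). This carbon is therefore brought in last, as CO, between an aryl iodide and a phenol.
- Target ⇒ (hydrogenolysis of two benzyl ethers) bis-benzyl depside ⇒ (Pd aryloxycarbonylation) ring B iodide + CO + ring A 4-O-benzyl-2,3-diol.
- Ring A diol ⇐ selective 4-O-benzylation ⇐ BBr3 demethylation ⇐ Friedel–Crafts acetylation ⇐ Kumada coupling of 5-bromo-1,2,3-trimethoxybenzene.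
- Ring B iodide ⇐ desilylative benzylation ⇐ iodination para to a bulky silyl ether ⇐ mono-demethylation ⇐ Kumada coupling of 1-bromo-3,5-dimethoxybenzene.
- No ring is formed: both benzene rings are bought and are joined through the new carbonyl in step 10.

Key step: step 10

Remark: the target is achiral, so no stereocontrol is needed. The two bromoarenes, the two Grignard solutions and CO are taken as commercial. Ring A is numbered as the acetophenone (acetyl-bearing carbon = C1).

**Step 1**
Reactants: 1 5-bromo-1,2,3-trimethoxybenzene; 2 pentylmagnesium bromide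
Product: 3 1,2,3-trimethoxy-5-pentylbenzene
Conditions: NiCl2(Ph2P(CH2)3PPh2) (2 mol %), THF, 0 °C → 50 °C
Reagents that add atoms: none
Why: Kumada–Tamao–Corriu coupling of an aryl bromide with a primary alkyl Grignard reagent, in which the chelating diphosphine on nickel should suppress β-hydride elimination and leave the aryl methyl ethers untouched.

**Step 2**
Reactants: 3 1,2,3-trimethoxy-5-pentylbenzene
Product: 4 1-(2,3,4-trimethoxy-6-pentylphenyl)ethan-1-one
Conditions: AcCl, AlCl3, CH2Cl2, 0 °C
Reagents that add atoms: acetyl chloride, CC(Cl)=O
Why: Friedel–Crafts acylation in which the two free ring carbons are equivalent by symmetry (each ortho to one methoxy group and para to another), so one regioisomer should form, and any methyl ether next to the ketone that AlCl3 cleaves converges in step 3.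

**Step 3**
Reactants: 4 1-(2,3,4-trimethoxy-6-pentylphenyl)ethan-1-one
Product: 5 1-(2,3,4-trihydroxy-6-pentylphenyl)ethan-1-one
Conditions: BBr3 (5 equiv), CH2Cl2, −78 °C → rt; then H2O
Reagents that add atoms: none
Why: Lewis-acid ether cleavage (BBr3 demethylation) of all three aryl methyl ethers, which an aryl ketone and an alkyl chain should tolerate.

**Step 4**
Reactants: 5 1-(2,3,4-trihydroxy-6-pentylphenyl)ethan-1-one
Product: 6 1-[4-(benzyloxy)-2,3-dihydroxy-6-pentylphenyl]ethan-1-one
Conditions: BnBr (1.05 equiv), NaHCO3, MeCN, 70 °C, N2
Reagents that add atoms: benzyl bromide, BrCc1ccccc1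
Why: Williamson etherification under weak-base control, in which only the most acidic hydroxyl (para to the acetyl group) should be ionised by NaHCO3, while the ortho hydroxyl is hydrogen-bonded to the ketone and the central one is the least acidic.

**Step 5**
Reactants: 7 1-bromo-3,5-dimethoxybenzene; 8 propylmagnesium bromide
Product: 9 1,3-dimethoxy-5-propylbenzene
Conditions: NiCl2(Ph2P(CH2)3PPh2) (2 mol %), THF, 0 °C → 50 °C
Reagents that add atoms: none
Why: Kumada–Tamao–Corriu coupling as in step 1, on an electron-rich aryl bromide with a primary alkyl Grignard reagent.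

**Step 6**
Reactants: 9 1,3-dimethoxy-5-propylbenzene
Product: 10 3-methoxy-5-propylphenol
Conditions: NaSEt (1.5 equiv), DMF, 140 °C; then aq. HCl
Reagents that add atoms: none
Why: Nucleophilic (SN2) demethylation by thiolate, which should stop after one ether because the phenoxide formed makes the second methoxy group a far poorer leaving group.

**Step 7**
Reactants: 10 3-methoxy-5-propylphenol
Product: 11 triisopropyl(3-methoxy-5-propylphenoxy)silane
Conditions: TIPSCl, imidazole, DMF, rt
Reagents that add atoms: chlorotriisopropylsilane, CC(C)[Si](Cl)(C(C)C)C(C)C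
Why: Silylation of an unhindered phenol, which installs a bulky group to control the regiochemistry of step 8.

**Step 8**
Reactants: 11 triisopropyl(3-methoxy-5-propylphenoxy)silane
Product: 12 (4-iodo-3-methoxy-5-propylphenoxy)triisopropylsilane
Conditions: NIS (1.0 equiv), CF3CO2H (cat.), MeCN, 0 °C → rt, dark
Reagents that add atoms: N-iodosuccinimide, O=C1CCC(=O)N1I
Why: Electrophilic aromatic iodination in which the triisopropylsilyl group shields both carbons ortho to the silyloxy oxygen, so iodine should enter at the remaining activated carbon, para to the silyloxy group and flanked by methoxy and propyl.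

**Step 9**
Reactants: 12 (4-iodo-3-methoxy-5-propylphenoxy)triisopropylsilane
Product: 14 5-(benzyloxy)-2-iodo-1-methoxy-3-propylbenzene, via cesium 4-iodo-3-methoxy-5-propylphenoxide 13 (not isolated)
Conditions: CsF, BnBr, DMF, rt → 50 °C
Reagents that add atoms: benzyl bromide, BrCc1ccccc1
Why: Fluoride-induced cleavage of the aryl silyl ether gives the phenoxide, which should be trapped in the same flask by Williamson benzylation, while the aryl iodide is inert to both reagents.

**Step 10**
Reactants: 14 5-(benzyloxy)-2-iodo-1-methoxy-3-propylbenzene; 15 carbon monoxide; 6 1-[4-(benzyloxy)-2,3-dihydroxy-6-pentylphenyl]ethan-1-one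
Product: 16 3-acetyl-6-(benzyloxy)-2-hydroxy-4-pentylphenyl 4-(benzyloxy)-2-methoxy-6-propylbenzoate
Conditions: Pd(OAc)2 (5 mol %), 4,5-bis(diphenylphosphino)-9,9-dimethylxanthene (7.5 mol %), CO (3 bar), Et3N (3 equiv), toluene, 90 °C
Reagents that add atoms: none
Why: Zerovalent palladium, generated from Pd(OAc)2 and the diphosphine, should add oxidatively into the carbon–iodine bond of 14, CO should insert to give a divalent aroylpalladium iodide, the triethylammonium phenoxide of 6 should displace iodide at the metal, and reductive elimination should form the carbonyl–oxygen bond and return zerovalent palladium. The closest known reaction is the palladium-catalysed aryloxycarbonylation of aryl halides with phenols (Heck-type carbonylation), run here as a three-component coupling that closes no ring and creates no stereocenter. Two skeletal bonds form, aryl–carbonyl and carbonyl–oxygen, and because the acyl–oxygen bond is made at the metal, the two ortho substituents of ring B that make the free acid hard to esterify should be tolerated. The step needs site selectivity among the ring A oxygens: the one para to acetyl is benzylated and the phenol ortho to acetyl is held in a hydrogen bond to the ketone and is a poor nucleophile, so the central phenol should be acylated, and an ester formed at the ortho oxygen could move to the central oxygen by a 1,2-acyl shift that restores the hydrogen bond. It also needs fast oxidative addition at an electron-rich, doubly ortho-substituted arene, which the iodide and the wide-bite-angle ligand should secure, the ligand also speeding the final reductive elimination.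

**Step 11**
Reactants: 16 3-acetyl-6-(benzyloxy)-2-hydroxy-4-pentylphenyl 4-(benzyloxy)-2-methoxy-6-propylbenzoate
Product: 17 3-acetyl-2,6-dihydroxy-4-pentylphenyl 4-hydroxy-2-methoxy-6-propylbenzoate
Conditions: H2 (1 atm), Pd/C (10% palladium on carbon), EtOAc, rt
Reagents that add atoms: none
Why: Catalytic hydrogenolysis of both aryl benzyl ethers under neutral conditions, which the hindered aryl ester, the methyl ether and the hydrogen-bonded aryl ketone should survive.

**Compound list**

1 | 5-bromo-1,2,3-trimethoxybenzene | COc1cc(Br)cc(OC)c1OC | starting material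
2 | pentylmagnesium bromide | CCCCC[Mg]Br | starting material
3 | 1,2,3-trimethoxy-5-pentylbenzene | CCCCCc1cc(OC)c(OC)c(OC)c1 | intermediate
4 | 1-(2,3,4-trimethoxy-6-pentylphenyl)ethan-1-one | CCCCCc1cc(OC)c(OC)c(OC)c1C(C)=O | intermediate
5 | 1-(2,3,4-trihydroxy-6-pentylphenyl)ethan-1-one | CCCCCc1cc(O)c(O)c(O)c1C(C)=O | intermediate
6 | 1-[4-(benzyloxy)-2,3-dihydroxy-6-pentylphenyl]ethan-1-one | CCCCCc1cc(OCc2ccccc2)c(O)c(O)c1C(C)=O | intermediate
7 | 1-bromo-3,5-dimethoxybenzene | COc1cc(Br)cc(OC)c1 | starting material
8 | propylmagnesium bromide | CCC[Mg]Br | starting material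
9 | 1,3-dimethoxy-5-propylbenzene | CCCc1cc(OC)cc(OC)c1 | intermediate
10 | 3-methoxy-5-propylphenol | CCCc1cc(O)cc(OC)c1 | intermediate
11 | triisopropyl(3-methoxy-5-propylphenoxy)silane | CCCc1cc(O[Si](C(C)C)(C(C)C)C(C)C)cc(OC)c1 | intermediate
12 | (4-iodo-3-methoxy-5-propylphenoxy)triisopropylsilane | CCCc1cc(O[Si](C(C)C)(C(C)C)C(C)C)cc(OC)c1I | intermediate
13 | cesium 4-iodo-3-methoxy-5-propylphenoxide | CCCc1cc([O-])cc(OC)c1I.[Cs+] | intermediate
14 | 5-(benzyloxy)-2-iodo-1-methoxy-3-propylbenzene | CCCc1cc(OCc2ccccc2)cc(OC)c1I | intermediate
15 | carbon monoxide | [C-]#[O+] | starting material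
16 | 3-acetyl-6-(benzyloxy)-2-hydroxy-4-pentylphenyl 4-(benzyloxy)-2-methoxy-6-propylbenzoate | CCCCCc1cc(OCc2ccccc2)c(OC(=O)c2c(CCC)cc(OCc3ccccc3)cc2OC)c(O)c1C(C)=O | intermediate
17 | 3-acetyl-2,6-dihydroxy-4-pentylphenyl 4-hydroxy-2-methoxy-6-propylbenzoate | CCCCCc1cc(O)c(OC(=O)c2c(CCC)cc(O)cc2OC)c(O)c1C(C)=O | target

**Step count**

Total: 11 steps. Longest linear sequence: 7 steps (steps 5, 6, 7, 8, 9, 10, 11, from 1-bromo-3,5-dimethoxybenzene). The ring A branch is steps 1–4.

**Steps most likely to fail**

1. Step 10 (carbonylative esterification). Oxidative addition and CO insertion at the electron-rich, doubly ortho-substituted iodide may be slow, so that reductive loss of iodine or binding of the catechol-type diol to palladium takes over; acylation may also go to the wrong oxygen. Fallback, from 14 back to 16 by classical acyl transfer: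
   - Iodine–magnesium exchange on 14 (iPrMgCl·LiCl, THF, −20 °C) should give [4-(benzyloxy)-2-methoxy-6-propylphenyl]magnesium chloride F1.
   - Quenching with CO2 and acidifying should give 4-(benzyloxy)-2-methoxy-6-propylbenzoic acid F2.
   - Trifluoroacetic anhydride in toluene at rt should convert F2 into 4-(benzyloxy)-2-methoxy-6-propylbenzoic trifluoroacetic anhydride F3, an acylium-type donor suited to hindered aroyl groups.
   - F3 should acylate the central phenol of diol 6, and the route is rejoined at 16.

2. Step 8 (iodination). Iodine may enter para to the methoxy group despite the silyl shield, a second iodine may add, or the acid may strip the silyl group so that the free phenol iodinates unselectively. Fallback, from phenol 10 back to 14, using a different substrate, a para-selective brominating agent and a halogen change: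
   - Bromination of 10 with tetrabutylammonium tribromide (Bu4NBr3) in CH2Cl2/MeOH should give 4-bromo-3-methoxy-5-propylphenol F4, which is separable from any ortho isomer because the ortho isomer is internally hydrogen-bonded.
   - Benzylation (BnBr, K2CO3, DMF) should give 5-(benzyloxy)-2-bromo-1-methoxy-3-propylbenzene F5.
   - Bromine–lithium exchange (n-BuLi, THF, −78 °C) should give [4-(benzyloxy)-2-methoxy-6-propylphenyl]lithium F6, and quenching with I2 rejoins the route at 14.

3. Step 4 (mono-benzylation). A second benzyl group may add at the central oxygen, and the pyrogallol-type triol may oxidise in air under base. Fallback, from triol 5 back to 6, replacing selective ionisation by protection and selective acyl exchange: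
   - Peracetylation of 5 (Ac2O, pyridine) should give 4-acetyl-5-pentylbenzene-1,2,3-triyl triacetate F7.
   - Heating F7 with BnBr, K2CO3 and KI in acetone should cleave only the most activated aryl acetate, para to the ketone, to potassium 2,3-diacetoxy-4-acetyl-5-pentylphenoxide F8.
   - F8 should be benzylated in the same flask to 3-acetyl-6-(benzyloxy)-4-pentyl-1,2-phenylene diacetate F9.
   - Methanolysis of the two remaining acetates (K2CO3, MeOH, 0 °C, N2) rejoins the route at 6.

**Further compounds**

F1 | step 10 | [4-(benzyloxy)-2-methoxy-6-propylphenyl]magnesium chloride | CCCc1cc(OCc2ccccc2)cc(OC)c1[Mg]Cl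
F2 | step 10 | 4-(benzyloxy)-2-methoxy-6-propylbenzoic acid | CCCc1cc(OCc2ccccc2)cc(OC)c1C(=O)O
F3 | step 10 | 4-(benzyloxy)-2-methoxy-6-propylbenzoic trifluoroacetic anhydride | CCCc1cc(OCc2ccccc2)cc(OC)c1C(=O)OC(=O)C(F)(F)F
F4 | step 8 | 4-bromo-3-methoxy-5-propylphenol | CCCc1cc(O)cc(OC)c1Br
F5 | step 8 | 5-(benzyloxy)-2-bromo-1-methoxy-3-propylbenzene | CCCc1cc(OCc2ccccc2)cc(OC)c1Br
F6 | step 8 | [4-(benzyloxy)-2-methoxy-6-propylphenyl]lithium | CCCc1cc(OCc2ccccc2)cc(OC)c1[Li]
F7 | step 4 | 4-acetyl-5-pentylbenzene-1,2,3-triyl triacetate | CCCCCc1cc(OC(C)=O)c(OC(C)=O)c(OC(C)=O)c1C(C)=O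
F8 | step 4 | potassium 2,3-diacetoxy-4-acetyl-5-pentylphenoxide | CCCCCc1cc([O-])c(OC(C)=O)c(OC(C)=O)c1C(C)=O.[K+]
F9 | step 4 | 3-acetyl-6-(benzyloxy)-4-pentyl-1,2-phenylene diacetate | CCCCCc1cc(OCc2ccccc2)c(OC(C)=O)c(OC(C)=O)c1C(C)=O
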